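**Retrosynthetic overview**
1. The only ring, the 1,2-dioxane, is closed last: a C3 hydroperoxide adds to the C6 ketone in acidic methanol, giving the methoxy peroxyketal (C6 under thermodynamic control) and the methyl ester.
2. The C3–OO stereocentre comes from an amine-catalysed enantioselective β-peroxidation of a 6-oxo-2-enal.
3. Key C4–C5 bond: an enolonium species (ketone α-carbon made electrophilic by trivalent iodine) is attacked by the γ-carbon of a crotonaldehyde silyl dienol ether; both carbons are normally nucleophilic.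
4. The C18 methyl ketone comes from Sonogashira coupling of hept-6-yn-2-one with (E)-1-iodoundec-1-en-10-yne (Takai olefination of dec-9-ynal).

Assumption: positions are numbered along the C22 acid chain (C1 ester carbon, C3 and C6 the ring stereocentres); the target is (3S,6R), with OMe and CH2CO2Me cis on the ring.
Assumption: commercial 1-(trimethylsilyloxy)buta-1,3-diene is used as supplied (mainly E).

**Route**

Step 1
Reactants: 1 hex-5-ynenitrile
Product: 2 hept-6-yn-2-one
Conditions: MeMgBr (2.3 equiv), Et2O–toluene, reflux; then 1 M aq. HCl, 0 °C → rt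
Reagents that add atoms: methylmagnesium bromide C[Mg]Br; water O
Why: Grignard addition to a nitrile stops at the N-magnesio ketimine (the first equivalent only deprotonates the alkyne), and acidic hydrolysis releases the methyl ketone.

Step 2
Reactants: 3 dec-9-yn-1-ol
Product: 4 dec-9-ynal
Conditions: TEMPO (10 mol%), PhI(OAc)2 (1.1 equiv), CH2Cl2, rt
Reagents that add atoms: none
Why: Oxoammonium (TEMPO) oxidation takes the primary alcohol to the aldehyde without over-oxidation and leaves the alkyne untouched.

Step 3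
Reactants: 4 dec-9-ynal
Product: 5 (1E)-1-iodoundec-1-en-10-yne
Conditions: CrCl2 (6 equiv), CHI3 (2 equiv), dioxane–THF 6:1, 0 °C → rt
Reagents that add atoms: iodoform IC(I)I
Why: Takai olefination: the gem-dichromium species from CHI3/CrCl2 adds to the aldehyde and eliminates to the (E)-vinyl iodide (E favoured in dioxane-rich solvent); the terminal alkyne is inert.

Step 4
Reactants: 5 (1E)-1-iodoundec-1-en-10-yne; 2 hept-6-yn-2-one
Product: 6 (8E)-octadec-8-ene-6,17-diyn-2-one
Conditions: 2 (4 equiv), PdCl2(PPh3)2 (3 mol%), CuI (5 mol%), Et3N (3 equiv), THF, rt; 5 added over 6 h by syringe pump; excess 2 recovered by distillation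
Reagents that add atoms: none
Why: Sonogashira coupling with retention of the E geometry; because 5 carries its own terminal alkyne, it is added slowly to a fourfold excess of the cheap alkyne 2 so that cross-coupling dominates statistically.

Step 5
Reactants: 6 (8E)-octadec-8-ene-6,17-diyn-2-one
Product: 7 trimethyl{[(8E)-18-(trimethylsilyl)octadeca-1,8-diene-6,17-diyn-2-yl]oxy}silane
Conditions: LDA (2.3 equiv) and TMSCl (2.6 equiv) premixed, THF, −78 °C, 6 added slowly, then → 0 °C; Et3N, pentane, filtration; used crude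
Reagents that add atoms: chlorotrimethylsilane C[Si](C)(C)Cl
Why: Kinetic enolate silylation: LDA deprotonates the methyl group and in-situ TMSCl traps the terminal silyl enol ether, while the second equivalent deliberately C-silylates the acidic terminal alkyne so that it cannot interfere here or in step 6.

Step 6
Reactants: 7 trimethyl{[(8E)-18-(trimethylsilyl)octadeca-1,8-diene-6,17-diyn-2-yl]oxy}silane; 8 (E)-1-(trimethylsilyloxy)buta-1,3-diene
Product: 10 (2E,12E)-6-oxo-22-(trimethylsilyl)docosa-2,12-diene-10,21-diynal, via enolonium species 9 (not isolated)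
Conditions: PhI(OH)OTs (1.1 equiv), BF3·OEt2 (1.2 equiv), CH2Cl2, −78 °C, 5 min; then 8 (2 equiv), −78 → −55 °C, 30 min; aq. NaHCO3 quench at −55 °C
Reagents that add atoms: none
Why: Proposed new method: BF3-activated PhI(OH)OTs converts the silyl enol ether into the O-bound trivalent-iodine enolate 9, a ketone α-cation equivalent, whose CH2 carbon (C5) is attacked by the terminal γ-carbon of siloxydiene 8 with loss of PhI, and the silyloxocarbenium then loses its silyl group to give the (E)-enal; the closest known reaction types are enolonium couplings of silyl enol ethers with allylsilanes and with second silyl enol ethers (unsymmetrical 1,4-diketones) and the γ-selective vinylogous Mukaiyama attack of 1-siloxydienes on cationic electrophiles.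

Step 7
Reactants: 11 2,3-dimethylbut-2-ene
Product: 12 2-methoxypropan-2-yl hydroperoxide
Conditions: O3, MeOH–CH2Cl2 1:4, −78 °C; N2 purge; kept as a CH2Cl2 stock solution, never concentrated to dryness
Reagents that add atoms: ozone [O-][O+]=O; methanol CO
Why: Ozonolysis with solvent trapping: the acetone carbonyl oxide from the tetrasubstituted alkene is captured by methanol as the α-methoxy hydroperoxide.

Step 8
Reactants: 10 (2E,12E)-6-oxo-22-(trimethylsilyl)docosa-2,12-diene-10,21-diynal; 12 2-methoxypropan-2-yl hydroperoxide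
Product: 13 (3S,12E)-3-[(2-methoxypropan-2-yl)peroxy]-6-oxo-22-(trimethylsilyl)docos-12-ene-10,21-diynal
Conditions: (R)-2-{bis[3,5-bis(trifluoromethyl)phenyl](trimethylsilyloxy)methyl}pyrrolidine (20 mol%), 12 (2 equiv), toluene, 0 °C, 24 h; used promptly
Reagents that add atoms: none
Why: Iminium-catalysed enantioselective peroxy-Michael addition of an α-alkoxyalkyl hydroperoxide to an enal, a known reaction type with diarylprolinol silyl ethers; in the E, s-trans iminium the diaryl(silyloxy)methyl group of the (R)-catalyst blocks one β-face, so the peroxide adds to the open face and sets C3 as S.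

Step 9
Reactants: 13 (3S,12E)-3-[(2-methoxypropan-2-yl)peroxy]-6-oxo-22-(trimethylsilyl)docos-12-ene-10,21-diynal
Product: 14 (3S,12E)-3-[(2-methoxypropan-2-yl)peroxy]-6-oxo-22-(trimethylsilyl)docos-12-ene-10,21-diynoic acid
Conditions: NaClO2 (3 equiv), NaH2PO4 (3 equiv), 2-methylbut-2-ene (20 equiv), t-BuOH–H2O 4:1, 0 °C → rt
Reagents that add atoms: sodium chlorite [Na+].[O-]Cl=O
Why: Pinnick oxidation converts the aldehyde to the acid under mildly acidic buffered conditions with hypochlorite scavenged, leaving the peroxide, ketone, enyne and the non-enolisable C3 centre untouched.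

Step 10
Reactants: 14 (3S,12E)-3-[(2-methoxypropan-2-yl)peroxy]-6-oxo-22-(trimethylsilyl)docos-12-ene-10,21-diynoic acid
Product: 18 methyl 2-[(3S,6R)-6-[(6E)-hexadec-6-ene-4,15-diyn-1-yl]-6-methoxy-1,2-dioxan-3-yl]acetate, via desilylated peroxy acid 15 (not isolated), via hydroperoxy keto acid 16 (not isolated), via dioxane acid 17 (not isolated)
Conditions: K2CO3 (1.5 equiv), MeOH, rt, 2 h; then TsOH·H2O (3.5 equiv), same flask, rt, 16–24 h
Reagents that add atoms: methanol CO
Why: K2CO3/MeOH cleaves the alkynyl C–Si bond while the substrate is a carboxylate that cannot undergo β-elimination; acidification then removes the peroxyketal by transketalisation, the freed hydroperoxide closes onto the C6 oxocarbenium (peroxyketalisation) and Fischer esterification finishes the target, with C6 set under thermodynamic control of the acid-reversible ketal (axial anomeric OMe, both carbon chains equatorial, which is 6R for 3S).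

**Compound list**
1 | hex-5-ynenitrile | N#CCCCC#C | starting material
2 | hept-6-yn-2-one | CC(=O)CCCC#C | intermediate
3 | dec-9-yn-1-ol | OCCCCCCCCC#C | starting material
4 | dec-9-ynal | O=CCCCCCCCC#C | intermediate
5 | (1E)-1-iodoundec-1-en-10-yne | I/C=C/CCCCCCCC#C | intermediate
6 | (8E)-octadec-8-ene-6,17-diyn-2-one | CC(=O)CCCC#C/C=C/CCCCCCCC#C | intermediate
7 | trimethyl{[(8E)-18-(trimethylsilyl)octadeca-1,8-diene-6,17-diyn-2-yl]oxy}silane | C=C(O[Si](C)(C)C)CCCC#C/C=C/CCCCCCCC#C[Si](C)(C)C | intermediate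
8 | (E)-1-(trimethylsilyloxy)buta-1,3-diene | C=C/C=C/O[Si](C)(C)C | starting material
9 | enolonium species, {[(8E)-18-(trimethylsilyl)octadeca-1,8-diene-6,17-diyn-2-yl]oxy}(phenyl)-λ3-iodanyl 4-methylbenzenesulfonate | C=C(OI(c1ccccc1)OS(=O)(=O)c1ccc(C)cc1)CCCC#C/C=C/CCCCCCCC#C[Si](C)(C)C | intermediate
10 | (2E,12E)-6-oxo-22-(trimethylsilyl)docosa-2,12-diene-10,21-diynal | O=C/C=C/CCC(=O)CCCC#C/C=C/CCCCCCCC#C[Si](C)(C)C | intermediate
11 | 2,3-dimethylbut-2-ene | CC(C)=C(C)C | starting material
12 | 2-methoxypropan-2-yl hydroperoxide | COC(C)(C)OO | intermediate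
13 | (3S,12E)-3-[(2-methoxypropan-2-yl)peroxy]-6-oxo-22-(trimethylsilyl)docos-12-ene-10,21-diynal | O=CC[C@@H](OOC(C)(C)OC)CCC(=O)CCCC#C/C=C/CCCCCCCC#C[Si](C)(C)C | intermediate
14 | (3S,12E)-3-[(2-methoxypropan-2-yl)peroxy]-6-oxo-22-(trimethylsilyl)docos-12-ene-10,21-diynoic acid | OC(=O)C[C@@H](OOC(C)(C)OC)CCC(=O)CCCC#C/C=C/CCCCCCCC#C[Si](C)(C)C | intermediate
15 | (3S,12E)-3-[(2-methoxypropan-2-yl)peroxy]-6-oxodocos-12-ene-10,21-diynoic acid | OC(=O)C[C@@H](OOC(C)(C)OC)CCC(=O)CCCC#C/C=C/CCCCCCCC#C | intermediate
16 | (3S,12E)-3-hydroperoxy-6-oxodocos-12-ene-10,21-diynoic acid | OC(=O)C[C@@H](OO)CCC(=O)CCCC#C/C=C/CCCCCCCC#C | intermediate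
17 | 2-[(3S,6R)-6-[(6E)-hexadec-6-ene-4,15-diyn-1-yl]-6-methoxy-1,2-dioxan-3-yl]acetic acid | C#CCCCCCCC/C=C/C#CCCC[C@]1(OC)CC[C@@H](CC(=O)O)OO1 | intermediate
18 | methyl 2-[(3S,6R)-6-[(6E)-hexadec-6-ene-4,15-diyn-1-yl]-6-methoxy-1,2-dioxan-3-yl]acetate | C#CCCCCCCC/C=C/C#CCCC[C@]1(OC)CC[C@@H](CC(=O)OC)OO1 | target

**Totals**
Total step count: 10. Longest linear sequence: 8 steps (3 → 4 → 5 → 6 → 7 → 10 → 13 → 14 → 18; steps 2, 3, 4, 5, 6, 8, 9, 10).

**Three steps most likely to fail**

Step 6 (key coupling). Risks are α- instead of γ-attack of the dienol ether, BF3-promoted Mukaiyama-type over-addition of excess 8 to the product aldehyde (hence only 2 equiv of 8 and a cold quench), and capture of the enolonium carbon by the internal alkyne. Fallback: it sets out from 7 and comes back at 10. Bromination of the silyl enol ether 7 (NBS, THF, −78 °C) gives the isolable α-bromo ketone (8E)-1-bromo-18-(trimethylsilyl)octadec-8-ene-6,17-diyn-2-one F5. This is coupled with 8 (3 equiv) by photoredox radical–polar crossover (Ir(ppy)3 1 mol%, 2,6-lutidine, MeCN, blue LEDs): the electrophilic α-keto radical adds to the terminal carbon of the siloxydiene, and oxidation and desilylation give 10.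

Step 8 (asymmetric peroxidation). Risks are an intramolecular aldol of the enamine intermediate onto the C6 ketone, epoxide formation or retro-addition, and a lower ee with this small hydroperoxide; the facial sense rests on the shielding model, and both catalyst enantiomers are commercial. Fallback: it sets out from 10 and comes back at 18.
- Pinnick oxidation of 10 gives (2E,12E)-6-oxo-22-(trimethylsilyl)docosa-2,12-diene-10,21-diynoic acid F6.
- K2CO3/MeOH followed by TsOH/MeOH gives methyl (2E,12E)-6-oxodocosa-2,12-diene-10,21-diynoate F7.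
- Ketalisation (HC(OMe)3, MeOH, TsOH cat.) and exchange with ethereal H2O2 gives racemic methyl (2E,12E)-6-hydroperoxy-6-methoxydocosa-2,12-diene-10,21-diynoate F8.
- Intramolecular peroxide conjugate addition (Et2NH, CF3CH2OH) and TsOH/MeOH equilibration at C6 give the cis-dioxane as a 1:1 mixture of 18 and its enantiomer, methyl 2-[(3R,6S)-6-[(6E)-hexadec-6-ene-4,15-diyn-1-yl]-6-methoxy-1,2-dioxan-3-yl]acetate F9.
- Preparative HPLC on a chiral stationary phase separates the two and delivers 18.

Step 4 (statistical Sonogashira). The risk is oligomer formation through the free alkyne of 5 and of the product. Fallback: it sets out from 3 and comes back at 7.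
- C-silylation of the alkyne of 3 (n-BuLi, TMSCl, acidic work-up) gives 10-(trimethylsilyl)dec-9-yn-1-ol F1.
- Oxidation as in step 2 gives 10-(trimethylsilyl)dec-9-ynal F2.
- Takai olefination as in step 3 gives (E)-(11-iodoundec-10-en-1-yn-1-yl)trimethylsilane F3.
- Sonogashira coupling with only 1.2 equiv of 2 gives (8E)-18-(trimethylsilyl)octadec-8-ene-6,17-diyn-2-one F4.
- Kinetic silylation (LDA 1.1 equiv, TMSCl) gives 7.

**Further compounds**
F1 | step 4 | 10-(trimethylsilyl)dec-9-yn-1-ol | C[Si](C)(C)C#CCCCCCCCCO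
F2 | step 4 | 10-(trimethylsilyl)dec-9-ynal | C[Si](C)(C)C#CCCCCCCCC=O
F3 | step 4 | (E)-(11-iodoundec-10-en-1-yn-1-yl)trimethylsilane | C[Si](C)(C)C#CCCCCCCC/C=C/I
F4 | step 4 | (8E)-18-(trimethylsilyl)octadec-8-ene-6,17-diyn-2-one | CC(=O)CCCC#C/C=C/CCCCCCCC#C[Si](C)(C)C
F5 | step 6 | (8E)-1-bromo-18-(trimethylsilyl)octadec-8-ene-6,17-diyn-2-one | BrCC(=O)CCCC#C/C=C/CCCCCCCC#C[Si](C)(C)C
F6 | step 8 | (2E,12E)-6-oxo-22-(trimethylsilyl)docosa-2,12-diene-10,21-diynoic acid | OC(=O)/C=C/CCC(=O)CCCC#C/C=C/CCCCCCCC#C[Si](C)(C)C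
F7 | step 8 | methyl (2E,12E)-6-oxodocosa-2,12-diene-10,21-diynoate | COC(=O)/C=C/CCC(=O)CCCC#C/C=C/CCCCCCCC#C
F8 | step 8 | methyl (2E,12E)-6-hydroperoxy-6-methoxydocosa-2,12-diene-10,21-diynoate (racemic) | COC(=O)/C=C/CCC(OC)(OO)CCCC#C/C=C/CCCCCCCC#C
F9 | step 8 | methyl 2-[(3R,6S)-6-[(6E)-hexadec-6-ene-4,15-diyn-1-yl]-6-methoxy-1,2-dioxan-3-yl]acetate | C#CCCCCCCC/C=C/C#CCCC[C@@]1(OC)CC[C@H](CC(=O)OC)OO1
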